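**Assumption:** atom labels C-1 to C-20 follow briarane numbering (C-1 quaternary ring-fusion carbon bearing C-15; C-2 carbinol; C-3=C-4; C-5 bearing C-16; C-7 lactone O–CH; C-8 tertiary carbinol; C-9; C-10; C-11 bearing C-20; C-12; C-13/C-14 epoxide; C-17 bearing C-18; C-19 lactone C=O). β is the face of the C-15 methyl; silyl groups and Bu3SnH are treated as reagents.

## Retrosynthetic overview

1. Target 36 ⇐ silyl ether 35 ⇐ seco-aldehyde 34: the ten-membered ring is closed last, at C-2–C-3, by NiCl2/CrCl2 alkenyl iodide–aldehyde coupling.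
2. 34 ⇐ 28: the γ-lactone (second ring) comes from hydroxyl-directed epoxidation of C-7=C-8 and invertive lactonisation, then acetylation, iododesilylation and C-2 oxidation.
3. 28 ⇐ ring-A aldehyde 14 + dienynoate 27 by nickel-catalysed reductive alkyne–aldehyde coupling (C-8–C-9).
4. 27 ⇐ dienyne 24 + diazo ester 26 by a new copper-catalysed enantioselective alkynyl C–H insertion (C-8–C-17); 24 by trans-hydrostannation/Stille coupling (C-4–C-5).
5. 14 ⇐ catalytic asymmetric Diels–Alder reaction of diene 4 with enal 2 (ring A, formed first), then reduction and epoxidation on a trans-lactone-locked ring.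

## Route

### Fragment A (ring-A aldehyde 14)

Step 1
Reactants: 1 methyl 3-methylbut-2-enoate
Product: 2 methyl (E)-3-methyl-4-oxobut-2-enoate
Conditions: SeO2 (1.1 equiv), dioxane, reflux
Reagents that add atoms: selenium dioxide O=[Se]=O
Why: Riley allylic oxidation takes the methyl group trans to the ester, giving the E enal with CHO and CO2Me trans.

Step 2
Reactants: 3 pent-1-en-3-one
Product: 4 (Z)-tert-butyldimethyl(penta-1,3-dien-3-yloxy)silane
Conditions: TBSOTf, Et3N, Et2O, 0 °C
Reagents that add atoms: tert-butyldimethylsilyl trifluoromethanesulfonate CC(C)(C)[Si](C)(C)OS(=O)(=O)C(F)(F)F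
Why: Soft enolisation and O-silylation of the ethyl ketone give the Z silyl enol ether, i.e. the diene with its terminal methyl in the outside position.

Step 3
Reactants: 2 methyl (E)-3-methyl-4-oxobut-2-enoate; 4 (Z)-tert-butyldimethyl(penta-1,3-dien-3-yloxy)silane
Product: 5 methyl 3-[(tert-butyldimethylsilyl)oxy]-6-formyl-2,6-dimethylcyclohex-3-ene-1-carboxylate (1-CO2Me, 2-Me and 6-Me mutually cis, CHO trans)
Conditions: (S)-1-(2-methylphenyl)-3,3-diphenyltetrahydro-1H,3H-pyrrolo[1,2-c][1,3,2]oxazaborole (20 mol %), (CF3SO2)2NH (18 mol %), CH2Cl2, −78 → −40 °C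
Reagents that add atoms: none
Why: Enantioselective Diels–Alder reaction under chiral oxazaborolidinium catalysis: the silyl enol ether terminus (C-11) attacks the enal β-carbon (C-10), the α-methyl enal reacts CHO-exo/ester-endo so that C-20, C-9 and C-15 end up cis, and the formyl-bound catalyst shields one enal face to set C-1, C-10 and C-11 (the antipodal catalyst would give ent-5).

Step 4
Reactants: 5 Diels–Alder adduct
Product: 7 trans-fused 6-[(tert-butyldimethylsilyl)oxy]-3a,7-dimethyl-3a,4,7,7a-tetrahydroisobenzofuran-1(3H)-one (3a-Me and 7-Me β, 7a-H α), via hydroxy ester 6 (not isolated)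
Conditions: NaBH4, THF/MeOH, −20 °C; then DBU (10 mol %), PhMe, 60 °C
Reagents that add atoms: none
Why: Chemoselective borohydride reduction of the aldehyde followed by base-catalysed lactonisation; the trans-fused lactone locks ring A in the half-chair with C-15 and C-20 both axial on the β face, which controls steps 6 and 8.

Step 5
Reactants: 7 lactone silyl enol ether
Product: 8 3a,7-dimethyl-3a,7a-dihydroisobenzofuran-1,6(3H,7H)-dione (C-12 enone, same ring-fusion configuration)
Conditions: Pd(OAc)2 (10 mol %), O2 (1 atm), DMSO, 40 °C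
Reagents that add atoms: none
Why: Saegusa–Ito dehydrogenation: the palladium enolate at C-13 undergoes β-hydride elimination toward C-14, giving the enone under neutral conditions that leave the epimerisable C-11 untouched.

Step 6
Reactants: 8 enone lactone
Product: 9 6β-hydroxy-3a,7-dimethyl-3a,6,7,7a-tetrahydroisobenzofuran-1(3H)-one (12β-OH, cis to C-20)
Conditions: NaBH4, CeCl3·7H2O, MeOH, −78 °C
Reagents that add atoms: none
Why: Luche 1,2-reduction in which hydride adds axially from the α face, anti to the axial C-20 methyl of the locked ring, giving the equatorial 12β-alcohol.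

Step 7
Reactants: 9 allylic alcohol lactone
Product: 10 6β-acetoxy-3a,7-dimethyl-3a,6,7,7a-tetrahydroisobenzofuran-1(3H)-one
Conditions: Ac2O, pyridine, DMAP (cat.), CH2Cl2, 0 °C
Reagents that add atoms: acetic anhydride CC(=O)OC(C)=O
Why: Acylation gives a temporary acetate that removes the syn-directing effect of the free 12β-hydroxyl before epoxidation.

Step 8
Reactants: 10 allylic acetate lactone
Product: 11 4α,5α-epoxide of 10 (13α,14α-epoxide, trans to the C-12 oxygen)
Conditions: mCPBA, CH2Cl2, 0 °C → rt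
Reagents that add atoms: 3-chloroperoxybenzoic acid OOC(=O)c1cccc(Cl)c1
Why: Prilezhaev epoxidation from the α face, opposite the axial C-15 methyl that flanks C-14 and anti to the allylic acetate, sets C-13 and C-14.

Step 9
Reactants: 11 epoxy acetate lactone
Product: 12 5-hydroxy-2-(hydroxymethyl)-N-methoxy-N,2,4-trimethyl-7-oxabicyclo[4.1.0]heptane-3-carboxamide (2-Me, 3-amide, 4-Me and 5-OH β; epoxide O and CH2OH α)
Conditions: MeNH(OMe)·HCl (5 equiv), i-PrMgCl (10 equiv), THF, −20 → 0 °C
Reagents that add atoms: N,O-dimethylhydroxylamine hydrochloride CNOC.Cl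
Why: Weinreb aminolysis by the magnesium amide opens the strained trans-lactone to the amide, frees the C-2 primary alcohol and also cleaves the temporary acetate.

Step 10
Reactants: 12 Weinreb amide diol
Product: 13 primary tert-butyldimethylsilyl ether of 12
Conditions: TBSCl, imidazole, DMF, 0 °C
Reagents that add atoms: tert-butyldimethylsilyl chloride CC(C)(C)[Si](C)(C)Cl
Why: Selective silylation of the primary hydroxyl over the hindered secondary C-12 hydroxyl flanked by the epoxide and C-11.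

Step 11
Reactants: 13 silylated Weinreb amide
Product: 14 2-{[(tert-butyldimethylsilyl)oxy]methyl}-5-hydroxy-2,4-dimethyl-7-oxabicyclo[4.1.0]heptane-3-carbaldehyde (2-Me, 3-CHO, 4-Me and 5-OH β; epoxide O and CH2OTBS α)
Conditions: i-Bu2AlH (2.2 equiv), THF, −78 °C; Rochelle salt
Reagents that add atoms: none
Why: Weinreb amide reduction stops at the chelated tetrahedral intermediate and releases the C-9 aldehyde on work-up; it is used at once to avoid C-10 epimerisation.

### Fragment B (dienynoate 27)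

Step 12
Reactants: 15 prop-2-yn-1-ol
Product: 16 3-bromoprop-2-yn-1-ol
Conditions: NBS, AgNO3 (5 mol %), acetone, rt
Reagents that add atoms: N-bromosuccinimide O=C1CCC(=O)N1Br
Why: Silver-catalysed electrophilic bromination of the terminal alkyne C–H.

Step 13
Reactants: 16 3-bromoprop-2-yn-1-ol; 17 ethynyltrimethylsilane
Product: 18 5-(trimethylsilyl)penta-2,4-diyn-1-ol
Conditions: CuCl (5 mol %), NH2OH·HCl (10 mol %), piperidine (2 equiv), THF, 0 °C
Reagents that add atoms: none
Why: Cadiot–Chodkiewicz coupling of the copper acetylide with the bromoalkyne gives the unsymmetrical diyne (C-5 to C-8 and C-16).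

Step 14
Reactants: 18 5-(trimethylsilyl)penta-2,4-diyn-1-ol
Product: 19 (Z)-2-(tributylstannyl)-5-(trimethylsilyl)pent-2-en-4-yn-1-ol
Conditions: Bu3SnH, [(C5Me5)RuCl]4 (2 mol %), CH2Cl2, rt
Reagents that add atoms: tributyltin hydride CCCC[SnH](CCCC)CCCC
Why: Hydroxyl-directed ruthenium-catalysed trans-hydrostannation puts tin on the alkyne carbon next to CH2OH (C-5) and H anti on C-6, so the alkynyl group is cis to tin and the C-5=C-6 geometry is fixed; the silyl-capped alkyne does not react.

Step 15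
Reactants: 17 ethynyltrimethylsilane
Product: 20 (iodoethynyl)trimethylsilane
Conditions: NIS, AgNO3 (5 mol %), DMF, rt
Reagents that add atoms: N-iodosuccinimide O=C1CCC(=O)N1I
Why: Silver-catalysed iodination of the terminal alkyne.

Step 16
Reactants: 20 (iodoethynyl)trimethylsilane
Product: 21 (Z)-(2-iodoethenyl)trimethylsilane
Conditions: 2-nitrobenzenesulfonylhydrazide, THF/i-PrOH, rt
Reagents that add atoms: none
Why: Diimide generated in the flask adds H2 syn to the iodoalkyne, giving the Z iodoalkene that carries C-3 and C-4.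

Step 17
Reactants: 19 alkenylstannane; 21 (Z)-(2-iodoethenyl)trimethylsilane
Product: 22 (E)-5-(trimethylsilyl)-2-[(Z)-2-(trimethylsilyl)ethenyl]pent-2-en-4-yn-1-ol
Conditions: Pd(PPh3)4 (5 mol %), Cu(O2CC4H3S) (copper thiophene-2-carboxylate, 1.5 equiv), [Bu4N][Ph2PO2] (1.5 equiv), DMF, rt
Reagents that add atoms: none
Why: Copper-assisted Stille coupling forms C-4–C-5 with retention at both alkenes under fluoride-free conditions that suppress protodestannylation.

Step 18
Reactants: 22 bis-silyl dienynol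
Product: 23 (E)-2-[(Z)-2-(trimethylsilyl)ethenyl]pent-2-en-4-yn-1-ol
Conditions: K2CO3 (0.2 equiv), MeOH, 0 °C
Reagents that add atoms: none
Why: Methanolysis cleaves only the alkynyl C–Si bond; the alkenylsilane is inert.

Step 19
Reactants: 23 terminal dienynol
Product: 24 tert-butyl({(E)-2-[(Z)-2-(trimethylsilyl)ethenyl]pent-2-en-4-yn-1-yl}oxy)diphenylsilane
Conditions: TBDPSCl, imidazole, CH2Cl2, rt
Reagents that add atoms: tert-butyldiphenylsilyl chloride CC(C)(C)[Si](Cl)(c1ccccc1)c1ccccc1
Why: Silylation protects the C-16 hydroxyl with a group that outlasts the later tert-butyldimethylsilyl removal.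

Step 20
Reactants: 25 methyl L-alaninate hydrochloride
Product: 26 methyl 2-diazopropanoate
Conditions: NaNO2, H2SO4 (cat.), H2O/CH2Cl2, 0 °C
Reagents that add atoms: sodium nitrite [Na+].[O-]N=O
Why: Diazotisation of the α-amino ester gives the α-diazo ester (the alanine stereocentre is lost by design).

Step 21
Reactants: 24 silyl-protected terminal dienyne; 26 methyl 2-diazopropanoate
Product: 27 methyl (2R,5E,7Z)-6-{[(tert-butyldiphenylsilyl)oxy]methyl}-2-methyl-8-(trimethylsilyl)octa-5,7-dien-3-ynoate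
Conditions: [Cu(MeCN)4]PF6 (5 mol %), chiral 2,2'-(propane-2,2-diyl)bis(4-tert-butyl-4,5-dihydrooxazole) (6 mol %) of the sense that gives (R)-27, 26 added over 6 h, CH2Cl2, −20 °C
Reagents that add atoms: none
Why: Proposed new method: enantioselective formal carbene insertion into the alkynyl C–H bond, in which the chiral bisoxazoline–copper acetylide of 24 takes up 26 as a copper carbene, 1,2-alkynyl migration forms the C-8–C-17 bond, and protonation of the resulting copper-bound enolate at C-17 by a second molecule of 24 inside the chiral pocket sets the (R) centre and regenerates the acetylide; the closest known reactions are the racemic copper iodide-catalysed coupling of terminal alkynes with diazo esters to 3-alkynoates and copper/bisoxazoline-catalysed enantioselective X–H insertions that rely on the same proton transfer, and the base-free cold conditions are chosen to avoid allene formation and racemisation.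

### Union and endgame

Step 22
Reactants: 14 ring-A aldehyde; 27 dienynoate
Product: 28 methyl (2R,3E,5E,7Z)-6-{[(tert-butyldiphenylsilyl)oxy]methyl}-3-[hydroxy(ring A)methyl]-2-methyl-8-(trimethylsilyl)octa-3,5,7-trienoate (ring A = the bicyclic unit of 14 attached through its former CHO carbon; C-9 carbinol as in the target)
Conditions: Ni(cod)2 [bis(1,5-cyclooctadiene)nickel] (10 mol %), tricyclopentylphosphine (20 mol %), Et3B (2.5 equiv), EtOAc, rt
Reagents that add atoms: none
Why: Nickel-catalysed reductive alkyne–aldehyde coupling: the conjugating alkene directs C–C bond formation to the distal alkyne carbon (C-8), syn addition of C-9 and H gives the 7E alkene, and Felkin–Anh attack on the aldehyde anti to the quaternary C-1 sets C-9.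

Step 23
Reactants: 28 dienyl allylic alcohol
Product: 30 γ-lactone triol (2,3-seco-briarane: C-19 lactone to O–C-7; free 8-, 9- and 12-OH; 2-O-TBS; 16-O-TBDPS; (3Z)-3-trimethylsilyl diene terminus), via epoxy ester 29 (not isolated)
Conditions: VO(acac)2 [vanadyl bis(acetylacetonate)] (5 mol %), t-BuOOH, CH2Cl2, 0 °C; then camphorsulfonic acid (10 mol %), H2O (2 equiv), rt
Reagents that add atoms: tert-butyl hydroperoxide CC(C)(C)OO; water O
Why: Vanadium-catalysed hydroxyl-directed epoxidation gives the erythro 7,8-epoxy alcohol (A(1,2) strain between the C-17 branch and C-10 in the vanadate transition state), then acid-catalysed lactonisation by the ester at the dienylic C-7 with inversion sets C-7 and leaves the epoxide oxygen as the C-8 tertiary hydroxyl.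

Step 24
Reactants: 30 γ-lactone triol
Product: 31 9,12-diacetate of 30
Conditions: Ac2O, pyridine, DMAP (cat.), CH2Cl2, 0 °C → rt
Reagents that add atoms: acetic anhydride CC(=O)OC(C)=O
Why: Acylation esterifies the two secondary hydroxyls and leaves the tertiary C-8 hydroxyl free.

Step 25
Reactants: 31 diacetate alkenylsilane
Product: 32 (3Z)-3-iodo analogue of 31
Conditions: NIS, (CF3)2CHOH, 0 °C
Reagents that add atoms: N-iodosuccinimide O=C1CCC(=O)N1I
Why: Ipso iododesilylation of the alkenylsilane proceeds with retention, giving the Z alkenyl iodide.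

Step 26
Reactants: 32 alkenyl iodide
Product: 33 C-2 primary alcohol
Conditions: HF·pyridine, pyridine, THF, 0 °C
Reagents that add atoms: none
Why: Buffered fluoride removes the tert-butyldimethylsilyl ether and spares the more robust tert-butyldiphenylsilyl ether, the acetates and the epoxide.

Step 27
Reactants: 33 primary alcohol
Product: 34 C-2 aldehyde (seco-aldehyde)
Conditions: Dess–Martin periodinane, CH2Cl2, 0 °C → rt
Reagents that add atoms: none
Why: Dess–Martin oxidation gives the non-enolisable neopentyl aldehyde; the tertiary hydroxyl cannot be oxidised.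

Step 28
Reactants: 34 iodo aldehyde
Product: 35 16-O-(tert-butyldiphenylsilyl) ether of the target
Conditions: CrCl2 (8 equiv), NiCl2 (0.1 equiv), DMSO/THF 3:1, rt, 2 mM
Reagents that add atoms: none
Why: Nozaki–Hiyama–Kishi macrocyclisation: nickel-catalysed formation of the alkenylchromium and its addition to the aldehyde close the ten-membered ring at C-2–C-3 with the acetates, lactone and epoxide tolerated and the ring enforcing the 3Z geometry; the alkenyl group is expected to attack the aldehyde face away from the C-15 methyl to give the C-2 carbinol of the target.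

Step 29
Reactants: 35 silyl ether
Product: 36 CNP0285414.3 (target)
Conditions: Bu4NF, AcOH (1:1), THF, 0 °C → rt
Reagents that add atoms: none
Why: Buffered fluoride desilylation frees the C-16 allylic alcohol without acetate migration or C-17 epimerisation.

## Compound list

1 | methyl 3-methylbut-2-enoate | COC(=O)C=C(C)C | starting material
2 | methyl (E)-3-methyl-4-oxobut-2-enoate | COC(=O)/C=C(\C)C=O | intermediate
3 | pent-1-en-3-one | CCC(=O)C=C | starting material
4 | (Z)-tert-butyldimethyl(penta-1,3-dien-3-yloxy)silane | C=C/C(O[Si](C)(C)C(C)(C)C)=C/C | intermediate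
5 | methyl 3-[(tert-butyldimethylsilyl)oxy]-6-formyl-2,6-dimethylcyclohex-3-ene-1-carboxylate (1-CO2Me, 2-Me, 6-Me cis; CHO trans) | COC(=O)[C@@H]1[C@H](C)C(O[Si](C)(C)C(C)(C)C)=CC[C@@]1(C)C=O | intermediate
6 | methyl 3-[(tert-butyldimethylsilyl)oxy]-6-(hydroxymethyl)-2,6-dimethylcyclohex-3-ene-1-carboxylate (same configuration) | COC(=O)[C@@H]1[C@H](C)C(O[Si](C)(C)C(C)(C)C)=CC[C@@]1(C)CO | intermediate (not isolated)
7 | trans-fused 6-[(tert-butyldimethylsilyl)oxy]-3a,7-dimethyl-3a,4,7,7a-tetrahydroisobenzofuran-1(3H)-one | O=C1[C@@H]2[C@H](C)C(O[Si](C)(C)C(C)(C)C)=CC[C@@]2(C)CO1 | intermediate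
8 | trans-fused 3a,7-dimethyl-3a,7a-dihydroisobenzofuran-1,6(3H,7H)-dione | O=C1[C@@H]2[C@H](C)C(=O)C=C[C@@]2(C)CO1 | intermediate
9 | 6β-hydroxy-3a,7-dimethyl-3a,6,7,7a-tetrahydroisobenzofuran-1(3H)-one | O=C1[C@@H]2[C@H](C)[C@H](O)C=C[C@@]2(C)CO1 | intermediate
10 | 6β-acetoxy-3a,7-dimethyl-3a,6,7,7a-tetrahydroisobenzofuran-1(3H)-one | O=C1[C@@H]2[C@H](C)[C@H](OC(C)=O)C=C[C@@]2(C)CO1 | intermediate
11 | 4α,5α-epoxide of 10 | O=C1[C@@H]2[C@H](C)[C@H](OC(C)=O)[C@H]3O[C@H]3[C@@]2(C)CO1 | intermediate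
12 | 5-hydroxy-2-(hydroxymethyl)-N-methoxy-N,2,4-trimethyl-7-oxabicyclo[4.1.0]heptane-3-carboxamide | CON(C)C(=O)[C@@H]1[C@H](C)[C@H](O)[C@H]2O[C@H]2[C@@]1(C)CO | intermediate
13 | 2-{[(tert-butyldimethylsilyl)oxy]methyl}-5-hydroxy-N-methoxy-N,2,4-trimethyl-7-oxabicyclo[4.1.0]heptane-3-carboxamide | CON(C)C(=O)[C@@H]1[C@H](C)[C@H](O)[C@H]2O[C@H]2[C@@]1(C)CO[Si](C)(C)C(C)(C)C | intermediate
14 | 2-{[(tert-butyldimethylsilyl)oxy]methyl}-5-hydroxy-2,4-dimethyl-7-oxabicyclo[4.1.0]heptane-3-carbaldehyde (ring-A aldehyde) | O=C[C@@H]1[C@H](C)[C@H](O)[C@H]2O[C@H]2[C@@]1(C)CO[Si](C)(C)C(C)(C)C | intermediate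
15 | prop-2-yn-1-ol | C#CCO | starting material
16 | 3-bromoprop-2-yn-1-ol | OCC#CBr | intermediate
17 | ethynyltrimethylsilane | C#C[Si](C)(C)C | starting material
18 | 5-(trimethylsilyl)penta-2,4-diyn-1-ol | OCC#CC#C[Si](C)(C)C | intermediate
19 | (Z)-2-(tributylstannyl)-5-(trimethylsilyl)pent-2-en-4-yn-1-ol | OC/C(=C/C#C[Si](C)(C)C)[Sn](CCCC)(CCCC)CCCC | intermediate
20 | (iodoethynyl)trimethylsilane | C[Si](C)(C)C#CI | intermediate
21 | (Z)-(2-iodoethenyl)trimethylsilane | I/C=C\[Si](C)(C)C | intermediate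
22 | (E)-5-(trimethylsilyl)-2-[(Z)-2-(trimethylsilyl)ethenyl]pent-2-en-4-yn-1-ol | C[Si](C)(C)C#C/C=C(CO)\C=C/[Si](C)(C)C | intermediate
23 | (E)-2-[(Z)-2-(trimethylsilyl)ethenyl]pent-2-en-4-yn-1-ol | C#C/C=C(CO)\C=C/[Si](C)(C)C | intermediate
24 | tert-butyl({(E)-2-[(Z)-2-(trimethylsilyl)ethenyl]pent-2-en-4-yn-1-yl}oxy)diphenylsilane | C#C/C=C(CO[Si](c1ccccc1)(c1ccccc1)C(C)(C)C)\C=C/[Si](C)(C)C | intermediate
25 | methyl L-alaninate hydrochloride | C[C@H](N)C(=O)OC.Cl | starting material
26 | methyl 2-diazopropanoate | COC(=O)C(C)=[N+]=[N-] | intermediate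
27 | methyl (2R,5E,7Z)-6-{[(tert-butyldiphenylsilyl)oxy]methyl}-2-methyl-8-(trimethylsilyl)octa-5,7-dien-3-ynoate | COC(=O)[C@H](C)C#C/C=C(CO[Si](c1ccccc1)(c1ccccc1)C(C)(C)C)\C=C/[Si](C)(C)C | intermediate
28 | methyl (2R,3E,5E,7Z)-6-{[(tert-butyldiphenylsilyl)oxy]methyl}-3-[hydroxy(ring A)methyl]-2-methyl-8-(trimethylsilyl)octa-3,5,7-trienoate | O[C@@H]([C@@H]1[C@H](C)[C@H](O)[C@H]2O[C@H]2[C@@]1(C)CO[Si](C)(C)C(C)(C)C)/C(=C/C=C(CO[Si](c3ccccc3)(c3ccccc3)C(C)(C)C)\C=C/[Si](C)(C)C)[C@@H](C)C(=O)OC | intermediate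
29 | 7,8-epoxide of 28 (epoxide oxygen erythro to the C-9 hydroxyl) | O[C@@H]([C@@H]1[C@H](C)[C@H](O)[C@H]2O[C@H]2[C@@]1(C)CO[Si](C)(C)C(C)(C)C)[C@@]3(O[C@H]3/C=C(CO[Si](c4ccccc4)(c4ccccc4)C(C)(C)C)\C=C/[Si](C)(C)C)[C@@H](C)C(=O)OC | intermediate (not isolated)
30 | 2,3-seco γ-lactone triol (8-, 9-, 12-OH free; 2-O-TBS; 16-O-TBDPS; 3-trimethylsilyl-(3Z)-diene) | O[C@@H]([C@@H]1[C@H](C)[C@H](O)[C@H]2O[C@H]2[C@@]1(C)CO[Si](C)(C)C(C)(C)C)[C@]3(O)[C@@H](/C=C(CO[Si](c4ccccc4)(c4ccccc4)C(C)(C)C)\C=C/[Si](C)(C)C)OC(=O)[C@@H]3C | intermediate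
31 | 9,12-diacetate of 30 | CC(=O)O[C@@H]([C@@H]1[C@H](C)[C@H](OC(C)=O)[C@H]2O[C@H]2[C@@]1(C)CO[Si](C)(C)C(C)(C)C)[C@]3(O)[C@@H](/C=C(CO[Si](c4ccccc4)(c4ccccc4)C(C)(C)C)\C=C/[Si](C)(C)C)OC(=O)[C@@H]3C | intermediate
32 | (3Z)-3-iodo analogue of 31 | CC(=O)O[C@@H]([C@@H]1[C@H](C)[C@H](OC(C)=O)[C@H]2O[C@H]2[C@@]1(C)CO[Si](C)(C)C(C)(C)C)[C@]3(O)[C@@H](/C=C(CO[Si](c4ccccc4)(c4ccccc4)C(C)(C)C)\C=C/I)OC(=O)[C@@H]3C | intermediate
33 | C-2 primary alcohol from 32 | CC(=O)O[C@@H]([C@@H]1[C@H](C)[C@H](OC(C)=O)[C@H]2O[C@H]2[C@@]1(C)CO)[C@]3(O)[C@@H](/C=C(CO[Si](c4ccccc4)(c4ccccc4)C(C)(C)C)\C=C/I)OC(=O)[C@@H]3C | intermediate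
34 | C-2 aldehyde (seco-aldehyde) | CC(=O)O[C@@H]([C@@H]1[C@H](C)[C@H](OC(C)=O)[C@H]2O[C@H]2[C@@]1(C)C=O)[C@]3(O)[C@@H](/C=C(CO[Si](c4ccccc4)(c4ccccc4)C(C)(C)C)\C=C/I)OC(=O)[C@@H]3C | intermediate
35 | 16-O-(tert-butyldiphenylsilyl) ether of the target | CC(=O)O[C@H]1[C@@H](C)[C@H]2[C@H](OC(C)=O)[C@]3(O)[C@@H](/C=C(CO[Si](c4ccccc4)(c4ccccc4)C(C)(C)C)\C=C/[C@@H](O)[C@]2(C)[C@@H]2O[C@H]12)OC(=O)[C@@H]3C | intermediate
36 | CNP0285414.3: 9,12-diacetoxy-2,8,16-trihydroxy-13α,14α-epoxybriara-3(Z),5(E)-diene γ-lactone (C-19 to O–C-7) | CC(=O)O[C@H]1[C@@H](C)[C@H]2[C@H](OC(C)=O)[C@]3(O)[C@@H](/C=C(CO)\C=C/[C@@H](O)[C@]2(C)[C@@H]2O[C@H]12)OC(=O)[C@@H]3C | target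

## Step count and risk

Total steps: 29. Longest linear sequence: 18 (steps 1, 3–11, 22–29).

Steps most likely to fail:

Step 21 (proposed copper-catalysed enantioselective alkynyl C–H insertion). Likely failure modes are low enantioselectivity, 1,2-hydride shift of the α-methyl carbene to methyl acrylate, or cyclopropanation of the diene. The fallback sets out from 24 and comes back at 27. Alkyne 24 and diazo ester 26 are coupled under the known ligand-free conditions (CuI, copper iodide, 5 mol %, MeCN, rt) to give racemic methyl (5E,7Z)-6-{[(tert-butyldiphenylsilyl)oxy]methyl}-2-methyl-8-(trimethylsilyl)octa-5,7-dien-3-ynoate F1. A lipase-mediated kinetic resolution (Candida rugosa lipase, pH 7 phosphate buffer/MTBE, rt) then hydrolyses the (S)-ester preferentially to (S)-6-{[(tert-butyldiphenylsilyl)oxy]methyl}-2-methyl-8-(trimethylsilyl)octa-5,7-dien-3-ynoic acid F2, and the unreacted (R)-ester 27 is recovered (at most 50 %).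

Step 22 (nickel-catalysed reductive coupling). The most likely failure is poor diastereoselectivity at C-9 with the hindered α-branched aldehyde. The fallback sets out from 28 obtained as a C-9 epimer mixture and comes back at 28. MnO2 in CH2Cl2 oxidises only the allylic C-9 alcohol (the C-12 hydroxyl is untouched) to the cross-conjugated C-9 dienone F3. Reagent-controlled reduction with the appropriate enantiomer of 1-methyl-3,3-diphenyltetrahydro-1H,3H-pyrrolo[1,2-c][1,3,2]oxazaborole (20 mol %) and catecholborane in toluene at −78 °C, with the α-branched dienyl group acting as the large substituent, then reinstalls the C-9 carbinol of 28.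

Step 28 (Nozaki–Hiyama–Kishi macrocyclisation). The risks are strain in the ten-membered ring, isomerisation of the Z alkenylchromium, and the wrong C-2 epimer. The fallback for the stereochemical outcome sets out from 35 obtained as a C-2 epimer mixture and comes back at 35. Dess–Martin periodinane in CH2Cl2 oxidises the only secondary alcohol to the macrocyclic C-2 dienone F4. NaBH4/CeCl3·7H2O in MeOH at −78 °C then reduces it 1,2 from the outer face of the ring, opposite the C-15 methyl, to give 35; the tertiary C-8 hydroxyl and the acetates are unaffected.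

## Further compounds

F1 | step 21 | racemic methyl (5E,7Z)-6-{[(tert-butyldiphenylsilyl)oxy]methyl}-2-methyl-8-(trimethylsilyl)octa-5,7-dien-3-ynoate | COC(=O)C(C)C#C/C=C(CO[Si](c1ccccc1)(c1ccccc1)C(C)(C)C)\C=C/[Si](C)(C)C
F2 | step 21 | (2S,5E,7Z)-6-{[(tert-butyldiphenylsilyl)oxy]methyl}-2-methyl-8-(trimethylsilyl)octa-5,7-dien-3-ynoic acid | OC(=O)[C@@H](C)C#C/C=C(CO[Si](c1ccccc1)(c1ccccc1)C(C)(C)C)\C=C/[Si](C)(C)C
F3 | step 22 | C-9 dienone from 28: methyl (2R,3E,5E,7Z)-6-{[(tert-butyldiphenylsilyl)oxy]methyl}-3-[(ring A)carbonyl]-2-methyl-8-(trimethylsilyl)octa-3,5,7-trienoate | O=C([C@@H]1[C@H](C)[C@H](O)[C@H]2O[C@H]2[C@@]1(C)CO[Si](C)(C)C(C)(C)C)/C(=C/C=C(CO[Si](c3ccccc3)(c3ccccc3)C(C)(C)C)\C=C/[Si](C)(C)C)[C@@H](C)C(=O)OC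
F4 | step 28 | 2-oxo analogue of 35 (macrocyclic C-2 dienone) | CC(=O)O[C@H]1[C@@H](C)[C@H]2[C@H](OC(C)=O)[C@]3(O)[C@@H](/C=C(CO[Si](c4ccccc4)(c4ccccc4)C(C)(C)C)\C=C/C(=O)[C@]2(C)[C@@H]2O[C@H]12)OC(=O)[C@@H]3C
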